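(All runs stem from a simulated flask from invented constants, noise included.)

Follow Z.

common to all: J 200 mM (held)

| charge | Z | remark | time |
|---|---|---|---|
| noon | 1.3 M | run made earlier |  |
| winter | 3 M | run made earlier |  |
| flask | 2.0 M |  | 8.0 d |

- noon (time / d: L / %, Z / %): 1.04: 10.3, 50.3; 1.67: 15.7, 25.5; 3.00: 14.0, 0; 5.00: 4.1, 0.3; 10.0: 0, 0
- winter (time / d: L / %, Z / %): 1.04: 4.1, 78.6; 1.67: 7.2, 68.4; 3.00: 8.7, 46.7; 5.00: 9.2, 18.5; 10.0: 0.1, 0.1

(standard deviation of a reading: 1 percentage point)

- time up to 8.0 d at which L stands highest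
- the amount of L, in percent of the Z charged, at that time
- the first time at which L reaches 9.2%, in the same percent, in d

- Z is a solid; its amount is given per volume of the solution
- at the start none of Z is in solution
- at the start none of J is in solution

Does the charge change how fast Z leaves? By 1.04 d the noon run has lost 0.646 M of Z and the winter run 0.642 M, the same within the scatter. So I treat the loss of Z as close to zero order and use the winter run as a molar clock for this flask.

When has that clock counted off this flask's 2.0 M? Between 3.00 d and 5.00 d the winter run loses Z at 0.423 M d⁻¹. The clearing time, the moment the winter run has lost as much Z as this flask is charged with, is therefore 3.95 d.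

What does L do on either side of it? In the winter run, with Z still read at 18.5% at 5.00 d, c(L) reads 0.261 M at 3.00 d and 0.276 M at 5.00 d. In the noon run, with Z read at 0% at 3.00 d, c(L) falls from 0.182 M to 0.0533 M by 5.00 d. So I put the peak at the clearing time, at 13.4% of this charge, and the winter readings cross 0.184 M at 1.45 d.

The forecast puts the peak at 4.1 d with 13.6%, higher than mine, and the level at 1.45 d, holding that “the charge only sets when it runs out”.

The flask gives its highest L at 3.95 d, with 13.1%, and reaches the level at 1.53 d.

    Z ⇌ E, rate k1*(cs1 - [E]) while solid is left; crystals form when [E] > cs1 (solubility = 1.10 M, k = 0.0290 h⁻¹)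
    E + G ⇌ L (K = 2.80 L mol⁻¹, k = 0.540 L mol⁻¹ h⁻¹)
    J ⇌ G, rate k3*(csat - [G]) (kL = 0.270 h⁻¹)
    E → X (k = 0.0360 h⁻¹)
    E → Q (k = 1.40 × 10⁻⁴ h⁻¹)

At 0.800 d this flask holds 74.3% Z, and at 3.95 d it holds 0%. The same charge stopped at 50 h is 1.86 d short of my clearing time of 3.95 d, and at 0.423 M d⁻¹ I reckon 39.4% of the charge still to go as Z. That neighbour holds 41.5%.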